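The seven-membered ring is read as a cyclohepta-1,4-diene (azulene locants of the target throughout): the C4 oxygen as a C3a=C4 silyl enol ether and the C6=C7 alkene flank the C5 methylene, which is the retron of a cis-divinylcyclopropane. A chiral dirhodium vinylcarbenoid cyclopropanates a 2-siloxydiene made from (S)-terpinen-4-ol by ring cleavage and aldol re-closure. The C4–C5–C6 cyclopropane then undergoes a Cope rearrangement in the same flask, which closes the seven-membered ring at C8–C8a, sets the quaternary C8a and breaks the temporary C4–C6 bond. C3 is bought; C3a and C4 are relayed from it. The ester that activates the carbenoid ends as the C6 methyl.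

Key step: step 8

Assumption: (S)-(+)-terpinen-4-ol is used enantiomerically pure; material of lower enantiomeric purity would be upgraded on a chiral phase before step 1.

Step 1
Reactants: 1 (S)-(+)-terpinen-4-ol
Product: 2 triethyl{[(1S)-4-methyl-1-(propan-2-yl)cyclohex-3-en-1-yl]oxy}silane
Conditions: Et3SiOTf, 2,6-lutidine, CH2Cl2, −78 to 0 °C
Reagents that add atoms: triethylsilyl trifluoromethanesulfonate, CC[Si](CC)(CC)OS(=O)(=O)C(F)(F)F
Why: A silyl triflate with a hindered pyridine base silylates the tertiary alcohol (silyl ether formation), which blocks hemiketal formation, retro-aldol cleavage and dehydration at this carbinol in the next steps.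

Step 2
Reactants: 2 triethyl{[(1S)-4-methyl-1-(propan-2-yl)cyclohex-3-en-1-yl]oxy}silane
Product: 4 (5R)-2-methyl-5-(propan-2-yl)-5-[(triethylsilyl)oxy]cyclopent-1-ene-1-carbaldehyde, via keto aldehyde 3 (not isolated)
Conditions: O3, CH2Cl2, −78 °C; Me2S, −78 °C to rt; then piperidine, AcOH (0.3 equiv each), benzene, 4 Å sieves, rt to 40 °C
Reagents that add atoms: ozone, [O-][O+]=O
Why: Ozonolysis cleaves the ring alkene to keto aldehyde 3, and piperidinium acetate turns the aldehyde into its enamine, which adds to the methyl ketone in a five-membered intramolecular aldol condensation and loses the new hydroxyl as water; the quaternary carbinol carbon is a spectator and keeps its configuration.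

Step 3
Reactants: 4 (5R)-2-methyl-5-(propan-2-yl)-5-[(triethylsilyl)oxy]cyclopent-1-ene-1-carbaldehyde
Product: 5 1-[(5R)-2-methyl-5-(propan-2-yl)-5-[(triethylsilyl)oxy]cyclopent-1-en-1-yl]ethan-1-ol (both carbinol epimers)
Conditions: MeMgBr, THF, −78 to 0 °C
Reagents that add atoms: methylmagnesium bromide, C[Mg]Br
Why: The non-enolisable enal takes the Grignard reagent in a 1,2-addition; the new carbinol centre is removed in step 4, so its configuration does not matter.

Step 4
Reactants: 5 1-[(5R)-2-methyl-5-(propan-2-yl)-5-[(triethylsilyl)oxy]cyclopent-1-en-1-yl]ethan-1-ol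
Product: 6 1-[(5R)-2-methyl-5-(propan-2-yl)-5-[(triethylsilyl)oxy]cyclopent-1-en-1-yl]ethan-1-one
Conditions: Dess–Martin periodinane, NaHCO3, CH2Cl2, 0 °C to rt
Reagents that add atoms: none
Why: Buffered Dess–Martin oxidation of the secondary allylic alcohol should give the methyl enone without touching the silyl ether.

Step 5
Reactants: 6 1-[(5R)-2-methyl-5-(propan-2-yl)-5-[(triethylsilyl)oxy]cyclopent-1-en-1-yl]ethan-1-one
Product: 7 tert-butyl(dimethyl)({1-[(5R)-2-methyl-5-(propan-2-yl)-5-[(triethylsilyl)oxy]cyclopent-1-en-1-yl]ethenyl}oxy)silane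
Conditions: tBuMe2SiOTf, Et3N, CH2Cl2, −78 to 0 °C
Reagents that add atoms: tert-butyldimethylsilyl trifluoromethanesulfonate, CC(C)(C)[Si](C)(C)OS(=O)(=O)C(F)(F)F
Why: Soft enolisation at the only α-methyl group (silyl enol ether formation) gives the cross-conjugated 2-siloxy-1,3-diene and places the future C4 oxygen on the carbon that will become a cyclopropane carbon.

Step 6
Reactants: 8 ethyl diazoacetate, 9 acetaldehyde
Product: 10 ethyl 2-diazo-3-hydroxybutanoate (racemic)
Conditions: DBU (10 mol %), MeCN, 0 °C to rt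
Reagents that add atoms: none
Why: The amidine base deprotonates the diazoacetate, which adds to the aldehyde (aldol-type addition of an α-diazo ester); the racemic carbinol is lost in step 7.

Step 7
Reactants: 10 ethyl 2-diazo-3-hydroxybutanoate
Product: 11 ethyl 2-diazobut-3-enoate
Conditions: POCl3, Et3N, CH2Cl2, 0 °C; used at once as a cold pentane solution
Reagents that add atoms: none
Why: Phosphorylation of the alcohol and base-induced elimination (dehydration) give the vinyldiazoacetate, which is carried on immediately because it cyclises to a pyrazole on standing.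

Step 8
Reactants: 7 tert-butyl(dimethyl)({1-[(5R)-2-methyl-5-(propan-2-yl)-5-[(triethylsilyl)oxy]cyclopent-1-en-1-yl]ethenyl}oxy)silane, 11 ethyl 2-diazobut-3-enoate
Product: 13 ethyl (3R,8aR)-4-[(tert-butyldimethylsilyl)oxy]-8a-methyl-3-(propan-2-yl)-3-[(triethylsilyl)oxy]-1,2,3,5,8,8a-hexahydroazulene-6-carboxylate, via cis-divinylcyclopropane 12 (not isolated)
Conditions: Rh2(S-DOSP)4 (1 mol %), pentane, −40 °C to rt, slow addition of 11; then toluene, 80 °C
Reagents that add atoms: none
Why: The dirhodium catalyst expels N2 from 11 and the electrophilic vinylcarbenoid attacks the unsubstituted CH2 terminus of the silyl enol ether of 7 (the ring alkene is tetrasubstituted and inert), closing the three-membered ring by carbene [2+1] transfer to give 12 with the carbenoid vinyl cis to the cyclopentenyl group, as with other 2-siloxy-1,3-dienes. Cyclopropane 12 then undergoes the divinylcyclopropane–cycloheptadiene (Cope) rearrangement through the boat transition state, so that the seven-membered ring closes by a concerted suprafacial [3,3] shift that makes C8–C8a, cleaves the temporary C4–C6 bond and leaves the C3a=C4 silyl enol ether and the C6=C7 enoate. The closest known reaction type is the tandem asymmetric cyclopropanation/Cope rearrangement (formal [4+3] cycloaddition) of vinyldiazoacetates with dienes under dirhodium prolinate catalysis, which also tolerates 2-methyl-1-vinylcycloalkenes that end as angular methyl groups. The only new stereocentre that remains, C8a, is set by the (1S,2R) configuration of the cyclopropane, which the catalyst dictates (the (S)-prolinate is chosen by the styrene model; the (R)-catalyst would give the C8a epimer) and which the boat geometry transfers without loss; in that boat the siloxy group lies next to the smaller oxygen substituent of C3, so catalyst and substrate should reinforce each other. The step needs site selectivity (secured by the electron-rich, unhindered enol ether), cis-divinyl geometry (donor group of the carbenoid cis to the alkenyl substituent), facial control (catalyst in a non-polar solvent, which also suppresses zwitterionic [3+2] paths) and enough heat for the methyl-bearing terminus to enter the boat (80 °C).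

Step 9
Reactants: 13 ethyl (3R,8aR)-4-[(tert-butyldimethylsilyl)oxy]-8a-methyl-3-(propan-2-yl)-3-[(triethylsilyl)oxy]-1,2,3,5,8,8a-hexahydroazulene-6-carboxylate
Product: 14 [(3R,8aR)-4-[(tert-butyldimethylsilyl)oxy]-8a-methyl-3-(propan-2-yl)-3-[(triethylsilyl)oxy]-1,2,3,5,8,8a-hexahydroazulen-6-yl]methanol
Conditions: iBu2AlH (2.5 equiv), CH2Cl2, −78 °C; Rochelle salt work-up
Reagents that add atoms: none
Why: The aluminium hydride reduces the conjugated ester to the primary allylic alcohol (1,2-reduction) while the silyl enol ether and the silyl ether stay inert.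

Step 10
Reactants: 14 [(3R,8aR)-4-[(tert-butyldimethylsilyl)oxy]-8a-methyl-3-(propan-2-yl)-3-[(triethylsilyl)oxy]-1,2,3,5,8,8a-hexahydroazulen-6-yl]methanol
Product: 16 tert-butyl{[(3R,8aR)-6,8a-dimethyl-3-(propan-2-yl)-3-[(triethylsilyl)oxy]-1,2,3,5,8,8a-hexahydroazulen-4-yl]oxy}dimethylsilane, via allylic mesylate 15 (not isolated)
Conditions: MeSO2Cl, Et3N, CH2Cl2, −40 °C; then LiEt3BH, THF, −40 to 0 °C
Reagents that add atoms: none
Why: Hydride displaces the primary allylic mesylate in an SN2 reaction (sulfonate reduction), which removes the oxidation level that served the carbenoid and leaves the C6 methyl without moving the alkene.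

Step 11
Reactants: 16 tert-butyl{[(3R,8aR)-6,8a-dimethyl-3-(propan-2-yl)-3-[(triethylsilyl)oxy]-1,2,3,5,8,8a-hexahydroazulen-4-yl]oxy}dimethylsilane
Product: 17 (3R,3aR,8aR)-3-hydroxy-6,8a-dimethyl-3-(propan-2-yl)-1,2,3,3a,8,8a-hexahydroazulen-4(5H)-one
Conditions: HF·pyridine, pyridine, THF, 0 °C to rt
Reagents that add atoms: none
Why: Fluoride cleaves the silyl enol ether and the tertiary silyl ether (desilylation), and the enol is protonated at C3a under thermodynamic control to the trans-fused ketone, in which the ring C–C(=O) bond is anti to the isopropyl group and the hydroxyl can hydrogen-bond to the ketone; the cold, buffered medium should keep the β,γ-alkene out of conjugation and avoid retro-aldol opening.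

Step 12
Reactants: 17 (3R,3aR,8aR)-3-hydroxy-6,8a-dimethyl-3-(propan-2-yl)-1,2,3,3a,8,8a-hexahydroazulen-4(5H)-one
Product: 18 (3R,3aS,4S,8aR)-6,8a-dimethyl-3-(propan-2-yl)-1,2,3,3a,4,5,8,8a-octahydroazulene-3,4-diol (jaeschkeanadiol)
Conditions: Me4NBH(OAc)3, AcOH, MeCN, −20 °C
Reagents that add atoms: none
Why: The tertiary hydroxyl exchanges onto boron and delivers hydride intramolecularly to the β-face of the ketone (Evans–Saksena hydroxyl-directed reduction), which should give the 1,3-anti diol with the C4 hydroxyl on the α-face.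

Step 13
Reactants: 18 (3R,3aS,4S,8aR)-6,8a-dimethyl-3-(propan-2-yl)-1,2,3,3a,4,5,8,8a-octahydroazulene-3,4-diol, 19 3,4-dimethoxybenzoyl chloride
Product: 20 (3R,3aS,4S,8aR)-3-hydroxy-6,8a-dimethyl-3-(propan-2-yl)-1,2,3,3a,4,5,8,8a-octahydroazulen-4-yl 3,4-dimethoxybenzoate
Conditions: Et3N, 4-dimethylaminopyridine, CH2Cl2, 0 °C to rt
Reagents that add atoms: none
Why: Nucleophilic acyl-transfer catalysis esterifies the secondary alcohol, while the tertiary alcohol is too hindered to react (pyridine-catalysed acylation).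

Compound list
1 | (S)-(+)-terpinen-4-ol, (1S)-4-methyl-1-(propan-2-yl)cyclohex-3-en-1-ol | CC1=CC[C@](O)(C(C)C)CC1 | starting material
2 | triethyl{[(1S)-4-methyl-1-(propan-2-yl)cyclohex-3-en-1-yl]oxy}silane | CC1=CC[C@](O[Si](CC)(CC)CC)(C(C)C)CC1 | intermediate
3 | (3S)-6-oxo-3-(propan-2-yl)-3-[(triethylsilyl)oxy]heptanal (keto aldehyde) | O=CC[C@](O[Si](CC)(CC)CC)(C(C)C)CCC(C)=O | intermediate
4 | (5R)-2-methyl-5-(propan-2-yl)-5-[(triethylsilyl)oxy]cyclopent-1-ene-1-carbaldehyde | O=CC1=C(C)CC[C@@]1(O[Si](CC)(CC)CC)C(C)C | intermediate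
5 | 1-[(5R)-2-methyl-5-(propan-2-yl)-5-[(triethylsilyl)oxy]cyclopent-1-en-1-yl]ethan-1-ol | CC(O)C1=C(C)CC[C@@]1(O[Si](CC)(CC)CC)C(C)C | intermediate
6 | 1-[(5R)-2-methyl-5-(propan-2-yl)-5-[(triethylsilyl)oxy]cyclopent-1-en-1-yl]ethan-1-one | CC(=O)C1=C(C)CC[C@@]1(O[Si](CC)(CC)CC)C(C)C | intermediate
7 | tert-butyl(dimethyl)({1-[(5R)-2-methyl-5-(propan-2-yl)-5-[(triethylsilyl)oxy]cyclopent-1-en-1-yl]ethenyl}oxy)silane | C=C(O[Si](C)(C)C(C)(C)C)C1=C(C)CC[C@@]1(O[Si](CC)(CC)CC)C(C)C | intermediate
8 | ethyl diazoacetate | CCOC(=O)C=[N+]=[N-] | starting material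
9 | acetaldehyde | CC=O | starting material
10 | ethyl 2-diazo-3-hydroxybutanoate | CCOC(=O)C(=[N+]=[N-])C(C)O | intermediate
11 | ethyl 2-diazobut-3-enoate | CCOC(=O)C(=[N+]=[N-])C=C | intermediate
12 | ethyl (1S,2R)-2-[(tert-butyldimethylsilyl)oxy]-1-ethenyl-2-[(5R)-2-methyl-5-(propan-2-yl)-5-[(triethylsilyl)oxy]cyclopent-1-en-1-yl]cyclopropane-1-carboxylate (cis-divinylcyclopropane) | C=C[C@@]1(C(=O)OCC)C[C@@]1(O[Si](C)(C)C(C)(C)C)C1=C(C)CC[C@@]1(O[Si](CC)(CC)CC)C(C)C | intermediate
13 | ethyl (3R,8aR)-4-[(tert-butyldimethylsilyl)oxy]-8a-methyl-3-(propan-2-yl)-3-[(triethylsilyl)oxy]-1,2,3,5,8,8a-hexahydroazulene-6-carboxylate | CCOC(=O)C1=CC[C@@]2(C)CC[C@@](O[Si](CC)(CC)CC)(C(C)C)C2=C(O[Si](C)(C)C(C)(C)C)C1 | intermediate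
14 | [(3R,8aR)-4-[(tert-butyldimethylsilyl)oxy]-8a-methyl-3-(propan-2-yl)-3-[(triethylsilyl)oxy]-1,2,3,5,8,8a-hexahydroazulen-6-yl]methanol | OCC1=CC[C@@]2(C)CC[C@@](O[Si](CC)(CC)CC)(C(C)C)C2=C(O[Si](C)(C)C(C)(C)C)C1 | intermediate
15 | [(3R,8aR)-4-[(tert-butyldimethylsilyl)oxy]-8a-methyl-3-(propan-2-yl)-3-[(triethylsilyl)oxy]-1,2,3,5,8,8a-hexahydroazulen-6-yl]methyl methanesulfonate (allylic mesylate) | CS(=O)(=O)OCC1=CC[C@@]2(C)CC[C@@](O[Si](CC)(CC)CC)(C(C)C)C2=C(O[Si](C)(C)C(C)(C)C)C1 | intermediate
16 | tert-butyl{[(3R,8aR)-6,8a-dimethyl-3-(propan-2-yl)-3-[(triethylsilyl)oxy]-1,2,3,5,8,8a-hexahydroazulen-4-yl]oxy}dimethylsilane | CC1=CC[C@@]2(C)CC[C@@](O[Si](CC)(CC)CC)(C(C)C)C2=C(O[Si](C)(C)C(C)(C)C)C1 | intermediate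
17 | (3R,3aR,8aR)-3-hydroxy-6,8a-dimethyl-3-(propan-2-yl)-1,2,3,3a,8,8a-hexahydroazulen-4(5H)-one | O=C1CC(C)=CC[C@@]2(C)CC[C@@](O)(C(C)C)[C@H]12 | intermediate
18 | (3R,3aS,4S,8aR)-6,8a-dimethyl-3-(propan-2-yl)-1,2,3,3a,4,5,8,8a-octahydroazulene-3,4-diol | O[C@H]1CC(C)=CC[C@@]2(C)CC[C@@](O)(C(C)C)[C@H]12 | intermediate
19 | 3,4-dimethoxybenzoyl chloride | COc1ccc(C(=O)Cl)cc1OC | starting material
20 | (3R,3aS,4S,8aR)-3-hydroxy-6,8a-dimethyl-3-(propan-2-yl)-1,2,3,3a,4,5,8,8a-octahydroazulen-4-yl 3,4-dimethoxybenzoate | COc1ccc(C(=O)O[C@H]2CC(C)=CC[C@@]3(C)CC[C@@](O)(C(C)C)[C@H]23)cc1OC | target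

Total step count: 13. Longest linear sequence: 11 steps (steps 1–5 and 8–13); steps 6 and 7 form the two-step side branch to 11.

Steps most likely to fail

Step 8 (key step). The carbenoid may add with its vinyl group trans to the cyclopentenyl group, or the siloxy/ester-substituted cyclopropane may open to a zwitterion before the Cope step. In either case cyclopentene by-products would form and catalyst control over C8a would be lost. The methyl-bearing terminus may also enter the boat too slowly. The fallback avoids the carbenoid and the ester altogether, sets out from 4 and comes back at 16. MeCH=CHCH2MgCl adds through its γ-carbon to enal 4 to give the branched homoallylic alcohol F1. Dess–Martin oxidation gives the β,γ-unsaturated ketone F2. tBuMe2SiOTf and Et3N give the silyl dienol ether F3. Et2Zn and CH2I2 cyclopropanate its enol ether alkene to the siloxy divinylcyclopropane F4. Heating in toluene at 110 °C should bring any trans isomer to the cis isomer and effect the same Cope ring expansion, which gives 16 with the C6 methyl already in place. The C8a configuration then rests on substrate control by C3 alone.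

Step 2. The ketone may act as the aldol donor and give the acetylcyclopentene regioisomer, or the enamine may expel the silyloxy group and dehydrate further to a cyclopentadiene. The fallback sets out from 3 and comes back at 4. Keto aldehyde 3 is isolated and cyclised with L-proline at low temperature only as far as the β-hydroxy aldehyde F5 (aldol addition without condensation). The Burgess reagent then dehydrates the only free hydroxyl, the newly formed tertiary one, so that the silyloxy group cannot be the one that leaves, and gives 4.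

Step 11. On unmasking, the β,γ-alkene may move into conjugation with the ketone, the free tertiary aldol may open by retro-aldol cleavage, or C3a may be protonated to the cis-fused isomer. The fallback never frees the β-hydroxy ketone, sets out from 16 and comes back at 20. One equivalent of Bu4NF buffered with AcOH at −40 °C cleaves only the enol ether and gives the silyloxy ketone F6, which can be equilibrated at C3a with DBU without risk of retro-aldol cleavage. NaBH4 attacks from the face opposite to the angular methyl and the silyloxy group and gives the C4-epimeric alcohol F7. A Mitsunobu reaction (PPh3, diisopropyl azodicarboxylate, 3,4-dimethoxybenzoic acid) inverts C4 and gives the silyl-protected ester F8. HF·pyridine removes the triethylsilyl group and gives 20.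

Further compounds
F1 | step 8 | 2-methyl-1-[(5R)-2-methyl-5-(propan-2-yl)-5-[(triethylsilyl)oxy]cyclopent-1-en-1-yl]but-3-en-1-ol | C=CC(C)C(O)C1=C(C)CC[C@@]1(O[Si](CC)(CC)CC)C(C)C
F2 | step 8 | 2-methyl-1-[(5R)-2-methyl-5-(propan-2-yl)-5-[(triethylsilyl)oxy]cyclopent-1-en-1-yl]but-3-en-1-one | C=CC(C)C(=O)C1=C(C)CC[C@@]1(O[Si](CC)(CC)CC)C(C)C
F3 | step 8 | tert-butyl(dimethyl)({2-methyl-1-[(5R)-2-methyl-5-(propan-2-yl)-5-[(triethylsilyl)oxy]cyclopent-1-en-1-yl]buta-1,3-dien-1-yl}oxy)silane | C=CC(C)=C(O[Si](C)(C)C(C)(C)C)C1=C(C)CC[C@@]1(O[Si](CC)(CC)CC)C(C)C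
F4 | step 8 | tert-butyl{[(1S,2R)-2-ethenyl-2-methyl-1-[(5R)-2-methyl-5-(propan-2-yl)-5-[(triethylsilyl)oxy]cyclopent-1-en-1-yl]cyclopropyl]oxy}dimethylsilane | C=C[C@@]1(C)C[C@@]1(O[Si](C)(C)C(C)(C)C)C1=C(C)CC[C@@]1(O[Si](CC)(CC)CC)C(C)C
F5 | step 2 | (5R)-2-hydroxy-2-methyl-5-(propan-2-yl)-5-[(triethylsilyl)oxy]cyclopentane-1-carbaldehyde | O=CC1C(C)(O)CC[C@@]1(O[Si](CC)(CC)CC)C(C)C
F6 | step 11 | (3R,3aR,8aR)-6,8a-dimethyl-3-(propan-2-yl)-3-[(triethylsilyl)oxy]-1,2,3,3a,8,8a-hexahydroazulen-4(5H)-one | O=C1CC(C)=CC[C@@]2(C)CC[C@@](O[Si](CC)(CC)CC)(C(C)C)[C@H]12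
F7 | step 11 | (3R,3aS,4R,8aR)-6,8a-dimethyl-3-(propan-2-yl)-3-[(triethylsilyl)oxy]-1,2,3,3a,4,5,8,8a-octahydroazulen-4-ol | O[C@@H]1CC(C)=CC[C@@]2(C)CC[C@@](O[Si](CC)(CC)CC)(C(C)C)[C@H]12
F8 | step 11 | (3R,3aS,4S,8aR)-6,8a-dimethyl-3-(propan-2-yl)-3-[(triethylsilyl)oxy]-1,2,3,3a,4,5,8,8a-octahydroazulen-4-yl 3,4-dimethoxybenzoate | COc1ccc(C(=O)O[C@H]2CC(C)=CC[C@@]3(C)CC[C@@](O[Si](CC)(CC)CC)(C(C)C)[C@H]23)cc1OC
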